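**Retrosynthetic overview**
1. Target ⇐ debenzylation ⇐ 6‑OH‑directed epoxidation of C8=C9 ⇐ desilylation ⇐ tertiary ester made by acylating, in the same flask, the C4 alkoxide formed when i‑PrMgCl adds to a trans‑fused 4‑ketone of the five‑membered ring (ring A).
2. The 4‑ketone ⇐ a bicyclic dienone ester by redox steps only: reduction/pivaloylation at C4 (temporary β‑blocking group), hydroboration of C5=C6 (sets 5‑H and 6‑OH), C14 ester → CH3, re‑oxidation of C4.
3. Key disconnection: C1–C10 of the seven‑membered ring, by retro divinylcyclopropane–cycloheptadiene (Cope) rearrangement and retro cyclopropanation, i.e. a formal [4+3] of 3‑methyl‑2‑vinylcyclopentenone with a rhodium vinylcarbenoid.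
4. Feature that allows it: in the seven‑membered ring the epoxide carbons C8–C9 and the pair C5–C6 (ring‑fusion CH and carbinol carbon) are both at alkene oxidation level, 1,4 to each other across the C7 methylene, with the C1–C10 σ bond opposite C7; C5=C1 is then the alkene of ring A.
5. Ring order: cyclopentenone (ring A, bought) → transient cyclopropane C6–C7–C8 → seven‑membered ring → epoxide.

Key step: step 3

Remark: daucane numbering is used for all bicyclic compounds (C1 quaternary ring‑fusion carbon bearing the C15 methyl; C2, C3; C4 oxygenated carbon of ring A; C5 ring‑fusion CH; C6 carbinol; C7; C8 bearing C14; C9; C10). β is the face of the C15 methyl. All bicyclic compounds are (1R). The target is (1R,4R,5S,6S,8R,9S): 4β‑acyloxy, 5α‑H, 6α‑OH, 8α,9α‑epoxide.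
Remark: compounds 1, 3 and 15, tributyl(vinyl)stannane and Rh2(S‑DOSP)4 (dirhodium tetrakis[(S)‑N‑(dodecylbenzenesulfonyl)prolinate]) are taken as purchased.

**Step 1**
Reactants: 1 2‑bromo‑3‑methylcyclopent‑2‑en‑1‑one
Product: 2 3‑methyl‑2‑vinylcyclopent‑2‑en‑1‑one
Conditions: Bu3SnCH=CH2, Pd(PPh3)4 (5 mol %), CuI (10 mol %), DMF, 60 °C
Reagents that add atoms: tributyl(vinyl)stannane, C=C[Sn](CCCC)(CCCC)CCCC
Why: Stille coupling at the electron‑poor α‑bromoenone C–Br bond, with CuI speeding transmetalation at the hindered position; no stereocentre is formed.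

**Step 2**
Reactants: 3 methyl but‑3‑enoate
Product: 4 methyl 2‑diazobut‑3‑enoate
Conditions: 4‑AcNHC6H4SO2N3, DBU, MeCN, 0 °C; kept cold and used at once
Reagents that add atoms: 4‑acetamidobenzenesulfonyl azide, CC(=O)Nc1ccc(cc1)S(=O)(=O)N=[N+]=[N-]
Why: Regitz diazo transfer to the α‑carbon of the vinylacetate (deprotonated by DBU to the dienolate), the usual way to vinyldiazoacetates; no stereocentre.

**Step 3**
Reactants: 2 3‑methyl‑2‑vinylcyclopent‑2‑en‑1‑one; 4 methyl 2‑diazobut‑3‑enoate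
Product: 6 methyl (1R)‑4‑oxo‑11,12,13‑trinordauca‑5,8‑dien‑14‑oate [methyl (3aR)‑3a‑methyl‑1‑oxo‑1,2,3,3a,4,7‑hexahydroazulene‑6‑carboxylate], via divinylcyclopropane 5 (not isolated)
Conditions: Rh2(S‑DOSP)4 (1 mol %), hexanes, −40 °C → rt, slow addition of 4 (1.5 equiv); then PhMe, 80 °C
Reagents that add atoms: none
Why: Rh2(S‑DOSP)4 turns 4 into a donor/acceptor vinylcarbenoid that cyclopropanates only the terminal vinyl group of 2 (the ring alkene is tetrasubstituted and electron‑poor), giving 5 with vinyl and cyclopentenyl cis as is usual for these carbenoids; 5 then undergoes the divinylcyclopropane–cycloheptadiene rearrangement through the obligatory boat transition state, in which the C6–C8 cyclopropane bond breaks while C1–C10 forms. The closest known reaction type is the tandem cyclopropanation/Cope (formal [4+3]) of vinyldiazoacetates with 2‑methyl‑1‑vinylcycloalkenes, which builds methyl‑bearing quaternary centres in the same way. The seven‑membered ring is closed by the [3,3]‑sigmatropic bond formation between the vinyl terminus C10 and the ring‑alkene terminus C1, the cyclopropane CH2 becoming C7 and the new alkenes appearing at C5=C6 and C8=C9. C1 is the only stereocentre of 6; it is fixed stereospecifically by the absolute configuration of 5 (chirality transfer through the boat), which the catalyst sets in the cyclopropanation, the S catalyst being chosen from the known facial preference of Rh2(S‑DOSP)4 ((1S,2S)‑cyclopropanes from styrene). The step needs chemoselectivity for the vinyl group, cis geometry of 5 and a Cope rate that outruns other fates of 5: the first two are inherent in donor/acceptor carbenoid cyclopropanation, and the C15 methyl, which points inward in the boat, only calls for mild heating.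

**Step 4**
Reactants: 6 methyl (1R)‑4‑oxo‑11,12,13‑trinordauca‑5,8‑dien‑14‑oate
Product: 7 methyl (1R,4S)‑4β‑hydroxy‑11,12,13‑trinordauca‑5,8‑dien‑14‑oate
Conditions: (R)‑Me‑CBS oxazaborolidine (20 mol %), BH3·SMe2, PhMe, −40 °C; MeOH quench
Reagents that add atoms: none
Why: Corey–Bakshi–Shibata reduction, in which the ketone is flanked by C3H2 (small) and the alkenyl carbon C5 (large), so the (R)‑catalyst should give the (4S) = 4β alcohol by reagent control, 1,2‑selectively and faster than borane touches the ester or the alkenes; this centre is temporary and is oxidised again in step 10.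

**Step 5**
Reactants: 7 methyl (1R,4S)‑4β‑hydroxy‑11,12,13‑trinordauca‑5,8‑dien‑14‑oate
Product: 8 methyl (1R,4S)‑4β‑pivaloyloxy‑11,12,13‑trinordauca‑5,8‑dien‑14‑oate
Conditions: t‑BuCOCl, pyridine, DMAP (cat.), CH2Cl2, 0 °C → rt
Reagents that add atoms: pivaloyl chloride, CC(C)(C)C(Cl)=O
Why: DMAP‑catalysed acylation of the secondary allylic alcohol; the pivalate survives borane, shields the β face and is later removed by i‑Bu2AlH together with the ester; no new stereocentre.

**Step 6**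
Reactants: 8 methyl (1R,4S)‑4β‑pivaloyloxy‑11,12,13‑trinordauca‑5,8‑dien‑14‑oate
Product: 9 methyl (1R)‑6α‑hydroxy‑4β‑pivaloyloxy‑5α‑H‑11,12,13‑trinordauc‑8‑en‑14‑oate (trans‑fused)
Conditions: BH3·THF, THF, 0 °C → rt; then NaBO3·4H2O, H2O, rt
Reagents that add atoms: sodium perborate tetrahydrate, [Na+].[O-]OB=O.O.O.O.O
Why: Brown hydroboration–oxidation: borane takes the electron‑rich C5=C6 (the enoate C8=C9 is deactivated), boron at C6 and hydrogen at C5, syn and on the α face because the β face at C5 is flanked by both the allylic pivalate on C4 and the C15 methyl on C1, which should give 5α‑H (trans fusion) and, after oxidation with retention, 6α‑OH.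

**Step 7**
Reactants: 9 methyl (1R)‑6α‑hydroxy‑4β‑pivaloyloxy‑5α‑H‑11,12,13‑trinordauc‑8‑en‑14‑oate
Product: 10 methyl (1R)‑6α‑(tert‑butyldimethylsilyloxy)‑4β‑pivaloyloxy‑5α‑H‑11,12,13‑trinordauc‑8‑en‑14‑oate
Conditions: TBSOTf, 2,6‑lutidine, CH2Cl2, −78 → 0 °C
Reagents that add atoms: tert‑butyldimethylsilyl triflate, CC(C)(C)[Si](C)(C)OS(=O)(=O)C(F)(F)F
Why: silylation of the hindered secondary alcohol with the triflate, so that C6–O stays masked through the reductions, the Grignard addition and the acylation; no new stereocentre.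

**Step 8**
Reactants: 10 methyl (1R)‑6α‑(tert‑butyldimethylsilyloxy)‑4β‑pivaloyloxy‑5α‑H‑11,12,13‑trinordauc‑8‑en‑14‑oate
Product: 11 (1R)‑6α‑(tert‑butyldimethylsilyloxy)‑5α‑H‑11,12,13‑trinordauc‑8‑ene‑4β,14‑diol
Conditions: i‑Bu2AlH (5 equiv), CH2Cl2, −78 → 0 °C; aq. potassium sodium tartrate
Reagents that add atoms: none
Why: i‑Bu2AlH reduces the enoate 1,2 to the primary allylic alcohol and cleaves the pivalate in the same operation, while the silyl ether and the isolated alkene are inert; no stereocentre is touched.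

**Step 9**
Reactants: 11 (1R)‑6α‑(tert‑butyldimethylsilyloxy)‑5α‑H‑11,12,13‑trinordauc‑8‑ene‑4β,14‑diol
Product: 13 (1R)‑6α‑(tert‑butyldimethylsilyloxy)‑5α‑H‑11,12,13‑trinordauc‑8‑en‑4β‑ol, via mesylate 12 (not isolated)
Conditions: MsCl (1.05 equiv), 2,4,6‑collidine, CH2Cl2, −40 °C; then LiEt3BH, THF, 0 °C
Reagents that add atoms: none
Why: the primary allylic hydroxyl is sulfonylated far faster than the hindered ring carbinol, and LiEt3BH then displaces the primary allylic mesylate by direct SN2 hydride attack, turning C14 into the methyl group without moving the C8=C9 alkene.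

**Step 10**
Reactants: 13 (1R)‑6α‑(tert‑butyldimethylsilyloxy)‑5α‑H‑11,12,13‑trinordauc‑8‑en‑4β‑ol
Product: 14 (1R,5S,6S)‑6α‑(tert‑butyldimethylsilyloxy)‑5α‑H‑11,12,13‑trinordauc‑8‑en‑4‑one [(3aR,8S,8aS)‑8‑(tert‑butyldimethylsilyloxy)‑3a,6‑dimethyl‑3,3a,4,7,8,8a‑hexahydroazulen‑1(2H)‑one]
Conditions: Dess–Martin periodinane, NaHCO3, CH2Cl2, 0 °C → rt
Reagents that add atoms: none
Why: Dess–Martin oxidation under buffered, non‑enolising conditions, so the C5 centre now α to the ketone keeps its trans configuration and the β‑silyloxy group is not eliminated.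

**Step 11**
Reactants: 15 4‑(benzyloxy)‑3‑methoxybenzoic acid
Product: 16 4‑(benzyloxy)‑3‑methoxybenzoyl chloride
Conditions: (COCl)2, DMF (cat.), CH2Cl2, 0 °C → rt; evaporate
Reagents that add atoms: oxalyl chloride, ClC(=O)C(Cl)=O
Why: standard acid chloride formation through the Vilsmeier‑type chloroiminium catalyst; the benzyl ether keeps the phenol masked.

**Step 12**
Reactants: 14 (1R,5S,6S)‑6α‑(tert‑butyldimethylsilyloxy)‑5α‑H‑11,12,13‑trinordauc‑8‑en‑4‑one; 16 4‑(benzyloxy)‑3‑methoxybenzoyl chloride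
Product: 18 (1R,4R,5S,6S)‑6α‑(tert‑butyldimethylsilyloxy)‑5α‑H‑dauc‑8‑en‑4β‑yl 4‑(benzyloxy)‑3‑methoxybenzoate, via magnesium alkoxide 17 (not isolated)
Conditions: i‑PrMgCl, LaCl3·2LiCl, THF, 0 °C; then 16, DMAP (cat.), 0 °C → rt
Reagents that add atoms: isopropylmagnesium chloride, CC(C)[Mg]Cl
Why: LaCl3·2LiCl‑promoted Grignard 1,2‑addition (which suppresses enolisation and β‑hydride reduction) should come from the α face, anti to the C15 methyl and to C6 with its silyloxy group, both of which lie on the β side of the trans‑fused cyclopentanone, giving 4α‑isopropyl/4β‑O; the hindered tertiary alkoxide is then acylated in the flask, where it is nucleophilic enough although the free alcohol would not be.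

**Step 13**
Reactants: 18 (1R,4R,5S,6S)‑6α‑(tert‑butyldimethylsilyloxy)‑5α‑H‑dauc‑8‑en‑4β‑yl 4‑(benzyloxy)‑3‑methoxybenzoate
Product: 19 (1R,4R,5S,6S)‑6α‑hydroxy‑5α‑H‑dauc‑8‑en‑4β‑yl 4‑(benzyloxy)‑3‑methoxybenzoate
Conditions: HF·pyridine, pyridine, THF, 0 °C → rt
Reagents that add atoms: none
Why: fluoride desilylation under mildly acidic buffered conditions, in which no alkoxide forms, so the tertiary ester should not shift from O4 to the neighbouring O6.

**Step 14**
Reactants: 19 (1R,4R,5S,6S)‑6α‑hydroxy‑5α‑H‑dauc‑8‑en‑4β‑yl 4‑(benzyloxy)‑3‑methoxybenzoate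
Product: 20 (1R,4R,5S,6S,8R,9S)‑8α,9α‑epoxy‑6α‑hydroxy‑5α‑H‑daucan‑4β‑yl 4‑(benzyloxy)‑3‑methoxybenzoate
Conditions: VO(acac)2 (5 mol %), t‑BuOOH, CH2Cl2, 0 °C → rt
Reagents that add atoms: tert‑butyl hydroperoxide, CC(C)(C)OO
Why: vanadium‑catalysed hydroxyl‑directed epoxidation: the homoallylic 6α‑OH should deliver the peroxide oxygen to the α face of the only alkene, C8=C9, which is also the face away from the axial C15 methyl, setting C8 and C9 together.

**Step 15**
Reactants: 20 (1R,4R,5S,6S,8R,9S)‑8α,9α‑epoxy‑6α‑hydroxy‑5α‑H‑daucan‑4β‑yl 4‑(benzyloxy)‑3‑methoxybenzoate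
Product: 21 (1R,4R,5S,6S,8R,9S)‑8α,9α‑epoxy‑6α‑hydroxy‑5α‑H‑daucan‑4β‑yl 4‑hydroxy‑3‑methoxybenzoate (CNP0315707.1)
Conditions: H2 (1 atm), Pd/C (10 %), EtOAc, rt
Reagents that add atoms: none
Why: hydrogenolysis of the aryl benzyl ether under neutral conditions, which should leave the non‑benzylic trisubstituted epoxide and the tertiary aryl ester alone and give no base‑induced acyl shift.

**Compound list**
1 | 2‑bromo‑3‑methylcyclopent‑2‑en‑1‑one | CC1=C(Br)C(=O)CC1 | starting material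
2 | 3‑methyl‑2‑vinylcyclopent‑2‑en‑1‑one | C=CC1=C(C)CCC1=O | intermediate
3 | methyl but‑3‑enoate | C=CCC(=O)OC | starting material
4 | methyl 2‑diazobut‑3‑enoate | C=CC(=[N+]=[N-])C(=O)OC | intermediate
5 | methyl (1S,2S)‑2‑(2‑methyl‑5‑oxocyclopent‑1‑en‑1‑yl)‑1‑vinylcyclopropane‑1‑carboxylate (vinyl and cyclopentenyl cis) | COC(=O)[C@]1(C=C)C[C@H]1C1=C(C)CCC1=O | intermediate (not isolated)
6 | methyl (1R)‑4‑oxo‑11,12,13‑trinordauca‑5,8‑dien‑14‑oate | O=C1CC[C@]2(C)CC=C(C(=O)OC)CC=C21 | intermediate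
7 | methyl (1R,4S)‑4β‑hydroxy‑11,12,13‑trinordauca‑5,8‑dien‑14‑oate | O[C@H]1CC[C@]2(C)CC=C(C(=O)OC)CC=C21 | intermediate
8 | methyl (1R,4S)‑4β‑pivaloyloxy‑11,12,13‑trinordauca‑5,8‑dien‑14‑oate | CC(C)(C)C(=O)O[C@H]1CC[C@]2(C)CC=C(C(=O)OC)CC=C21 | intermediate
9 | methyl (1R)‑6α‑hydroxy‑4β‑pivaloyloxy‑5α‑H‑11,12,13‑trinordauc‑8‑en‑14‑oate | CC(C)(C)C(=O)O[C@H]1CC[C@]2(C)CC=C(C(=O)OC)C[C@H](O)[C@H]21 | intermediate
10 | methyl (1R)‑6α‑(tert‑butyldimethylsilyloxy)‑4β‑pivaloyloxy‑5α‑H‑11,12,13‑trinordauc‑8‑en‑14‑oate | CC(C)(C)C(=O)O[C@H]1CC[C@]2(C)CC=C(C(=O)OC)C[C@H](O[Si](C)(C)C(C)(C)C)[C@H]21 | intermediate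
11 | (1R)‑6α‑(tert‑butyldimethylsilyloxy)‑5α‑H‑11,12,13‑trinordauc‑8‑ene‑4β,14‑diol | O[C@H]1CC[C@]2(C)CC=C(CO)C[C@H](O[Si](C)(C)C(C)(C)C)[C@H]21 | intermediate
12 | 14‑methanesulfonate of 11 | O[C@H]1CC[C@]2(C)CC=C(COS(C)(=O)=O)C[C@H](O[Si](C)(C)C(C)(C)C)[C@H]21 | intermediate (not isolated)
13 | (1R)‑6α‑(tert‑butyldimethylsilyloxy)‑5α‑H‑11,12,13‑trinordauc‑8‑en‑4β‑ol | O[C@H]1CC[C@]2(C)CC=C(C)C[C@H](O[Si](C)(C)C(C)(C)C)[C@H]21 | intermediate
14 | (1R,5S,6S)‑6α‑(tert‑butyldimethylsilyloxy)‑5α‑H‑11,12,13‑trinordauc‑8‑en‑4‑one | O=C1CC[C@]2(C)CC=C(C)C[C@H](O[Si](C)(C)C(C)(C)C)[C@H]21 | intermediate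
15 | 4‑(benzyloxy)‑3‑methoxybenzoic acid | COc1cc(C(=O)O)ccc1OCc1ccccc1 | starting material
16 | 4‑(benzyloxy)‑3‑methoxybenzoyl chloride | COc1cc(C(Cl)=O)ccc1OCc1ccccc1 | intermediate
17 | chloromagnesium (1R,4R,5S,6S)‑6α‑(tert‑butyldimethylsilyloxy)‑5α‑H‑dauc‑8‑en‑4β‑olate | CC(C)[C@]1(O[Mg]Cl)CC[C@]2(C)CC=C(C)C[C@H](O[Si](C)(C)C(C)(C)C)[C@H]21 | intermediate (not isolated)
18 | (1R,4R,5S,6S)‑6α‑(tert‑butyldimethylsilyloxy)‑5α‑H‑dauc‑8‑en‑4β‑yl 4‑(benzyloxy)‑3‑methoxybenzoate | COc1cc(C(=O)O[C@@]2(C(C)C)CC[C@]3(C)CC=C(C)C[C@H](O[Si](C)(C)C(C)(C)C)[C@H]32)ccc1OCc1ccccc1 | intermediate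
19 | (1R,4R,5S,6S)‑6α‑hydroxy‑5α‑H‑dauc‑8‑en‑4β‑yl 4‑(benzyloxy)‑3‑methoxybenzoate | COc1cc(C(=O)O[C@@]2(C(C)C)CC[C@]3(C)CC=C(C)C[C@H](O)[C@H]32)ccc1OCc1ccccc1 | intermediate
20 | (1R,4R,5S,6S,8R,9S)‑8α,9α‑epoxy‑6α‑hydroxy‑5α‑H‑daucan‑4β‑yl 4‑(benzyloxy)‑3‑methoxybenzoate | COc1cc(C(=O)O[C@@]2(C(C)C)CC[C@]3(C)C[C@@H]4O[C@]4(C)C[C@H](O)[C@H]32)ccc1OCc1ccccc1 | intermediate
21 | (1R,4R,5S,6S,8R,9S)‑8α,9α‑epoxy‑6α‑hydroxy‑5α‑H‑daucan‑4β‑yl 4‑hydroxy‑3‑methoxybenzoate | COc1cc(C(=O)O[C@@]2(C(C)C)CC[C@]3(C)C[C@@H]4O[C@]4(C)C[C@H](O)[C@H]32)ccc1O | target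

**Step count and risks**
Total: 15 steps. Longest linear sequence: 13 steps (1 → 21 through steps 1, 3–10 and 12–15).

Step 3. What may go wrong: incomplete enantiofacial discrimination in the carbene transfer to the hindered, twisted vinyl group, or loss of 4 by electrocyclisation to a pyrazole before transfer. Fallback: setting out from 2 and 4, the formal [4+3] is run with achiral Rh2(OPiv)4 (excess 4, refluxing hexanes), which gives 6 together with its enantiomer, methyl (1S)‑4‑oxo‑11,12,13‑trinordauca‑5,8‑dien‑14‑oate F1. The reagent‑controlled (R)‑CBS reduction of step 4 then turns the two enantiomers into diastereomers, 7 and methyl (1S,4S)‑4‑hydroxy‑11,12,13‑trinordauca‑5,8‑dien‑14‑oate F2, which are separated by chromatography; the route is rejoined at 7.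

Step 6. What may go wrong: attack of borane on the β face (cis‑fused 5β,6β isomer), or slow reaction at the hindered alkene with competing reduction of the enoate. Fallback: setting out from 8, OsO4 (cat.)/N‑methylmorpholine N‑oxide dihydroxylates C5=C6 on the α face to methyl (1R)‑5α,6α‑dihydroxy‑4β‑pivaloyloxy‑11,12,13‑trinordauc‑8‑en‑14‑oate F3. Thiocarbonyldiimidazole (PhMe, 80 °C) closes the cyclic 5,6‑thionocarbonate F4. Bu3SnH/AIBN (PhMe, 100 °C) then cleaves the C5–O bond regioselectively (tertiary radical, Barton‑type deoxygenation); the radical should take hydrogen on the α face, and hydrolytic work‑up of the O6 thiolcarbonate returns 9.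

Step 12. What may go wrong: enolisation or β‑hydride reduction of the hindered ketone by the secondary Grignard reagent, incomplete O‑acylation of the tertiary alkoxide, or a silyl shift from O6 to O4 before acylation. Fallback: setting out from 14, isopropenylmagnesium bromide/CeCl3 (THF, −78 °C; smaller nucleophile without β‑hydrogen) gives the tertiary allylic alcohol (1R,4S,5S,6S)‑6α‑(tert‑butyldimethylsilyloxy)‑5α‑H‑dauca‑8,11‑dien‑4β‑ol F5, which is isolated. It is deprotonated with MeMgBr and acylated with 16 to (1R,4S,5S,6S)‑6α‑(tert‑butyldimethylsilyloxy)‑5α‑H‑dauca‑8,11‑dien‑4β‑yl 4‑(benzyloxy)‑3‑methoxybenzoate F6. Chemoselective hydrogenation of the 1,1‑disubstituted alkene with RhCl(PPh3)3/H2 (benzene, rt) then gives 18.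

**Further compounds**
F1 | step 3 | methyl (1S)‑4‑oxo‑11,12,13‑trinordauca‑5,8‑dien‑14‑oate (enantiomer of 6) | O=C1CC[C@@]2(C)CC=C(C(=O)OC)CC=C21
F2 | step 3 | methyl (1S,4S)‑4‑hydroxy‑11,12,13‑trinordauca‑5,8‑dien‑14‑oate | O[C@H]1CC[C@@]2(C)CC=C(C(=O)OC)CC=C21
F3 | step 6 | methyl (1R)‑5α,6α‑dihydroxy‑4β‑pivaloyloxy‑11,12,13‑trinordauc‑8‑en‑14‑oate | CC(C)(C)C(=O)O[C@H]1CC[C@]2(C)CC=C(C(=O)OC)C[C@H](O)[C@]21O
F4 | step 6 | cyclic 5α,6α‑thionocarbonate of F3 | CC(C)(C)C(=O)O[C@H]1CC[C@]2(C)CC=C(C(=O)OC)C[C@@H]3OC(=S)O[C@@]321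
F5 | step 12 | (1R,4S,5S,6S)‑6α‑(tert‑butyldimethylsilyloxy)‑5α‑H‑dauca‑8,11‑dien‑4β‑ol | C=C(C)[C@]1(O)CC[C@]2(C)CC=C(C)C[C@H](O[Si](C)(C)C(C)(C)C)[C@H]21
F6 | step 12 | (1R,4S,5S,6S)‑6α‑(tert‑butyldimethylsilyloxy)‑5α‑H‑dauca‑8,11‑dien‑4β‑yl 4‑(benzyloxy)‑3‑methoxybenzoate | COc1cc(C(=O)O[C@@]2(C(C)=C)CC[C@]3(C)CC=C(C)C[C@H](O[Si](C)(C)C(C)(C)C)[C@H]32)ccc1OCc1ccccc1
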